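A direct plan would start from the purchased arene A1, 1,4-dimethoxy-2-methylbenzene, and build the side chain on it.
Friedel–Crafts chloroacetylation of A1 with AlCl3 and loss of the ortho methyl ether would give the o-hydroxyaryl chloromethyl ketone A2; silylation, asymmetric transfer hydrogenation and base closure would give the aryl oxirane A3.
The benzylic oxirane C–H of A3 would then be lithiated, trapped with a one-carbon electrophile and acylated to the silyl-protected epoxy ester A4, and fluoride would exchange the silyl group for the tigloyl group.
Weakest would be the lithiation and hydroxymethylation of the oxirane: the quaternary stereocentre would rest on the configurational stability of a benzylic oxiranyllithium (a carbenoid that can racemise or ring-open) and on clean capture of a monomeric C1 electrophile.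
Second, putting the silyl group on and exchanging it at the end would be two operations that add no complexity, the latter on the most advanced material, where a free o-hydroxyaryl oxirane opens easily.
Third, the Friedel–Crafts step on A1 would have to find one ring position and cleave one of two methyl ethers beside a reactive CH2Cl group.

Plan of the new route (benzene ring: C1 carries the tiglate oxygen, C2 the oxirane, C3 H, C4 OCH3, C5 CH3, C6 H): the retrosynthesis cuts the aryl O–acyl bond and three ring bonds, C1–C2, C1–C6 and C3–C4.
C2/C3 become a terminal alkyne that already carries the finished (R)-oxirane ester, C1 with its oxygen becomes carbon monoxide, and C4–C5–C6 with OCH3 and CH3 become an isopropenyl(methoxy)carbene complex of chromium.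
The enabling feature is the 1,4-dioxygenated benzene ring whose two oxygens differ (methyl ether at C4, ester at C1), with the carbon substituent at C2 next to the ester oxygen and H at C3 and C6: the native pattern of a Dötz benzannulation.
The oxirane ring arises first (asymmetric epoxidation of an enynol); the benzene ring arises last, in the final step.
No oxiranyl anion is needed, because the quaternary centre is set by reagent control on an allylic alcohol; no phenol protecting group is used, because the phenol is acylated in the flask in which it forms; no substitution or demethylation has to be steered on an existing ring.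

Key step: step 6

Assumptions: 2-bromoprop-2-en-1-ol and (2E)-2-methylbut-2-enoic anhydride are taken as purchasable; in the fallback for step 2 the lipase is assumed to acylate the (R)-alcohol faster, which would have to be confirmed by experiment.

Step 1
Reactants: 1 2-bromoprop-2-en-1-ol; 2 ethynyltrimethylsilane
Product: 3 2-methylidene-4-(trimethylsilyl)but-3-yn-1-ol
Conditions: PdCl2(PPh3)2 (2 mol %), CuI (4 mol %), iPr2NH (3 equiv), THF, rt
Reagents that add atoms: none
Why: Sonogashira coupling of a vinyl bromide with a terminal alkyne tolerates the free allylic alcohol, and the silyl cap keeps the small enynol non-volatile and prevents alkyne homocoupling.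

Step 2
Reactants: 3 2-methylidene-4-(trimethylsilyl)but-3-yn-1-ol
Product: 4 [(2S)-2-[(trimethylsilyl)ethynyl]oxiran-2-yl]methanol
Conditions: Ti(OiPr)4 (0.2 equiv), L-(+)-DIPT (0.26 equiv), t-BuOOH (2 equiv, isooctane), 4 Å MS, CH2Cl2, −20 °C
Reagents that add atoms: tert-butyl hydroperoxide, CC(C)(C)OO
Why: Katsuki–Sharpless asymmetric epoxidation of a 2-substituted allylic alcohol, in which the titanium-bound hydroxyl directs the peroxide to the 1,1-disubstituted alkene and L-(+)-tartrate should deliver oxygen to the face that gives the (S)-epoxy alcohol (the sense that turns 2-methylprop-2-en-1-ol into (S)-2-methylglycidol), so the quaternary stereocentre of the target is set here; the alkynyl group makes the tertiary carbon a poor cation, so titanium-promoted opening should be slow.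

Step 3
Reactants: 4 [(2S)-2-[(trimethylsilyl)ethynyl]oxiran-2-yl]methanol; 5 3-methylbutanoic anhydride
Product: 6 [(2R)-2-[(trimethylsilyl)ethynyl]oxiran-2-yl]methyl 3-methylbutanoate
Conditions: 5 (1.3 equiv), Et3N (2 equiv), DMAP (5 mol %), CH2Cl2, 0 °C
Reagents that add atoms: none
Why: DMAP-catalysed O-acylation of the primary alcohol leaves the geometry untouched (the descriptor changes from S to R only because CH2O-acyl now outranks the ring CH2), and base cannot erode the centre because the Payne rearrangement of a 2,2-disubstituted glycidol is degenerate and returns the same enantiomer.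

Step 4
Reactants: 6 [(2R)-2-[(trimethylsilyl)ethynyl]oxiran-2-yl]methyl 3-methylbutanoate
Product: 7 [(2R)-2-ethynyloxiran-2-yl]methyl 3-methylbutanoate
Conditions: Bu4NF (1.1 equiv), AcOH (1.2 equiv), THF, 0 °C
Reagents that add atoms: none
Why: Fluoride cleaves the C(sp)–Si bond selectively (protodesilylation of an alkynylsilane), and the acetic acid buffer keeps the medium non-basic so that the ester and the oxirane should survive.

Step 5
Reactants: 8 2-bromoprop-1-ene; 9 hexacarbonylchromium Cr(CO)6
Product: 12 pentacarbonyl[methoxy(prop-1-en-2-yl)methylidene]chromium (CO)5Cr=C(OCH3)C(CH3)=CH2, via prop-1-en-2-yllithium 10 (not isolated), via lithium acylchromate 11 (not isolated)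
Conditions: t-BuLi (2.0 equiv), Et2O, −78 °C; 9 (1.0 equiv), Et2O, 0 °C → rt; Me3OBF4 (1.5 equiv), CH2Cl2, 0 °C
Reagents that add atoms: trimethyloxonium tetrafluoroborate, C[O+](C)C.F[B-](F)(F)F
Why: Fischer synthesis of an alkoxycarbene complex, in which lithium–bromine exchange gives the alkenyllithium, this adds to a carbonyl ligand of Cr(CO)6 to give the acylchromate, and the hard oxonium salt methylates it on oxygen.

Step 6
Reactants: 7 [(2R)-2-ethynyloxiran-2-yl]methyl 3-methylbutanoate; 12 pentacarbonyl[methoxy(prop-1-en-2-yl)methylidene]chromium; 13 (2E)-2-methylbut-2-enoic anhydride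
Product: 17 2-[(2R)-2-[(3-methylbutanoyloxy)methyl]oxiran-2-yl]-4-methoxy-5-methylphenyl (2E)-2-methylbut-2-enoate (CNP0108422.1), via chromium-bound dienylketene 14 (not isolated), via chromium-bound phenol 15 (not isolated), via chromium-bound aryl tiglate 16 (not isolated)
Conditions: 12 (1.3 equiv), 13 (2 equiv), Et3N (3 equiv), THF (0.05 M), 50 °C, Ar; then DMAP (0.1 equiv), rt; then air, MeCN, daylight, rt
Reagents that add atoms: none
Why: Dötz benzannulation: thermal loss of one CO from 12 lets the alkyne coordinate and insert into the Cr=C bond with its unsubstituted carbon bonding to the carbene carbon (new C3–C4 bond), CO insertion at the chromium-bound carbon (new C1–C2 bond) gives the η4-dienylketene 14, and closure onto the isopropenyl CH2 (new C1–C6 bond) followed by tautomerisation gives the Cr(CO)3-bound 4-methoxyphenol 15. The closest known reaction type is the benzannulation of alkenyl(methoxy)carbene complexes of chromium with terminal alkynes that carry an oxygenated propargylic carbon, run with an anhydride and a tertiary amine so that the phenol is acylated as it forms; here the anhydride is 13, the phenol is captured as the tiglate 16 while still bound to the electron-withdrawing Cr(CO)3 group, and air and light then release the metal. The only ring closed is the benzene ring, by six-electron electrocyclisation of the dienylketene, and the oxirane is a spectator. No stereocentre is made: the quaternary carbon cannot enolise and passes through unchanged, and the two Cr(CO)3 face isomers of 15 and 16 converge on decomplexation. The step needs regiocontrol (oxirane-bearing carbon next to the new C–O), secured by the terminal alkyne whose quaternary substituent is the large group, and differentiation of the two ring oxygens, secured because the C4 oxygen arrives as OCH3 from the carbene and the C1 oxygen as the only free OH from CO. It also needs the oxirane to survive next to a phenol, which the acylation in the flask should secure; the isovalerate and the oxirane should be inert to zerovalent chromium carbonyl species and Et3N at 50 °C, and the ethynyloxirane itself is the untested element.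

**Compound list**
1 | 2-bromoprop-2-en-1-ol | C=C(Br)CO | starting material
2 | ethynyltrimethylsilane | C#C[Si](C)(C)C | starting material
3 | 2-methylidene-4-(trimethylsilyl)but-3-yn-1-ol | C=C(CO)C#C[Si](C)(C)C | intermediate
4 | [(2S)-2-[(trimethylsilyl)ethynyl]oxiran-2-yl]methanol | C[Si](C)(C)C#C[C@]1(CO)CO1 | intermediate
5 | 3-methylbutanoic anhydride | CC(C)CC(=O)OC(=O)CC(C)C | starting material
6 | [(2R)-2-[(trimethylsilyl)ethynyl]oxiran-2-yl]methyl 3-methylbutanoate | C[Si](C)(C)C#C[C@]1(COC(=O)CC(C)C)CO1 | intermediate
7 | [(2R)-2-ethynyloxiran-2-yl]methyl 3-methylbutanoate | C#C[C@]1(COC(=O)CC(C)C)CO1 | intermediate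
8 | 2-bromoprop-1-ene | C=C(C)Br | starting material
9 | hexacarbonylchromium Cr(CO)6 | O=C=[Cr](=C=O)(=C=O)(=C=O)(=C=O)=C=O | starting material
10 | prop-1-en-2-yllithium | [Li]C(C)=C | intermediate
11 | lithium pentacarbonyl(2-methylprop-2-enoyl)chromate Li[(CO)5CrC(O)C(CH3)=CH2] | C=C(C)C([O-])=[Cr](=C=O)(=C=O)(=C=O)(=C=O)=C=O.[Li+] | intermediate
12 | pentacarbonyl[methoxy(prop-1-en-2-yl)methylidene]chromium (CO)5Cr=C(OCH3)C(CH3)=CH2 | COC(C(C)=C)=[Cr](=C=O)(=C=O)(=C=O)(=C=O)=C=O | intermediate
13 | (2E)-2-methylbut-2-enoic anhydride (tiglic anhydride) | C/C=C(\C)C(=O)OC(=O)/C(C)=C/C | starting material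
14 | {(2R)-2-[(3E)-4-methoxy-5-methyl-1-oxohexa-1,3,5-trien-2-yl]oxiran-2-yl}methyl 3-methylbutanoate, η4-bound to Cr(CO)3 (metal fragment written as a separate component) | C=C(C)/C(OC)=C\C(=C=O)[C@]1(COC(=O)CC(C)C)CO1.O=C=[Cr](=C=O)=C=O | intermediate
15 | tricarbonyl{η6-[(2R)-2-(2-hydroxy-5-methoxy-4-methylphenyl)oxiran-2-yl]methyl 3-methylbutanoate}chromium, (arene)Cr(CO)3, both face isomers (metal fragment written as a separate component) | COc1cc([C@]2(COC(=O)CC(C)C)CO2)c(O)cc1C.O=C=[Cr](=C=O)=C=O | intermediate
16 | tricarbonyl{η6-2-[(2R)-2-[(3-methylbutanoyloxy)methyl]oxiran-2-yl]-4-methoxy-5-methylphenyl (2E)-2-methylbut-2-enoate}chromium, (arene)Cr(CO)3, both face isomers (metal fragment written as a separate component) | C/C=C(\C)C(=O)Oc1cc(C)c(OC)cc1[C@]1(COC(=O)CC(C)C)CO1.O=C=[Cr](=C=O)=C=O | intermediate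
17 | 2-[(2R)-2-[(3-methylbutanoyloxy)methyl]oxiran-2-yl]-4-methoxy-5-methylphenyl (2E)-2-methylbut-2-enoate | C/C=C(\C)C(=O)Oc1cc(C)c(OC)cc1[C@]1(COC(=O)CC(C)C)CO1 | target

Total step count: 6. Longest linear sequence: 5 (steps 1, 2, 3, 4 and 6; step 5 is a one-step branch that joins in step 6).

**Steps most likely to fail**

1. Step 6. What may go wrong: slow capture of the hindered chromium-bound phenol by the anhydride, so that the neighbouring phenol opens the oxirane; isomerisation of the ethynyloxirane by coordinatively unsaturated chromium carbonyl fragments before it enters the benzannulation; or diversion of the ketene intermediate away from electrocyclisation.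
Fallback (from 3, back at 17): the oxirane would be kept out of the chromium chemistry and made after the ring.
Silylation of 3 (TBSCl, imidazole, CH2Cl2) would give tert-butyldimethyl{[2-methylidene-4-(trimethylsilyl)but-3-yn-1-yl]oxy}silane F1, and K2CO3 in MeOH would free the alkyne to give tert-butyldimethyl[(2-methylidenebut-3-yn-1-yl)oxy]silane F2.
The same benzannulation with 12, 13 and Et3N (conjugated enynes are established partners, the alkenyl-bearing carbon ending next to the new oxygen) would give, after release of chromium in air, 2-{3-[(tert-butyldimethylsilyl)oxy]prop-1-en-2-yl}-4-methoxy-5-methylphenyl (2E)-2-methylbut-2-enoate F3.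
HF·pyridine in THF would give 2-(3-hydroxyprop-1-en-2-yl)-4-methoxy-5-methylphenyl (2E)-2-methylbut-2-enoate F4.
A Katsuki–Sharpless epoxidation with Ti(OiPr)4, L-(+)-DIPT and t-BuOOH (same facial sense as in step 2) would give 2-[(2S)-2-(hydroxymethyl)oxiran-2-yl]-4-methoxy-5-methylphenyl (2E)-2-methylbut-2-enoate F5, and acylation with 5 (Et3N, DMAP) would give 17.

2. Step 2. What may go wrong: sluggish oxygen transfer to the electron-poor enyne alkene, with erosion of facial selectivity or titanium-promoted opening of the product at the long reaction times needed.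
Fallback (from 3, back at 4): hydroxyl-directed racemic epoxidation of 3 (VO(acac)2 cat., t-BuOOH, CH2Cl2) would give rac-{2-[(trimethylsilyl)ethynyl]oxiran-2-yl}methanol F6.
Kinetic resolution by lipase-catalysed acylation (Burkholderia cepacia lipase, vinyl acetate, t-BuOMe), a known way to resolve 2-substituted oxiranemethanols, would convert the (R)-alcohol into [(2S)-2-[(trimethylsilyl)ethynyl]oxiran-2-yl]methyl acetate F7 and leave (S)-4, separated by chromatography.

3. Step 4. What may go wrong: acyl transfer from the isovalerate or opening of the oxirane by fluoride or acetate during the desilylation, and loss of the small product on concentration.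
Fallback (from 4, back at 7): the silyl group would be removed before the ester is made.
K2CO3 in MeOH at 0 °C would give [(2S)-2-ethynyloxiran-2-yl]methanol F8 (the Payne rearrangement of its alkoxide is degenerate and returns the same enantiomer).
F8 would be acylated with 5 (Et3N, DMAP, CH2Cl2) in the extract, without concentration to dryness, to give 7.

**Further compounds**
F1 | step 6 | tert-butyldimethyl{[2-methylidene-4-(trimethylsilyl)but-3-yn-1-yl]oxy}silane | C=C(CO[Si](C)(C)C(C)(C)C)C#C[Si](C)(C)C
F2 | step 6 | tert-butyldimethyl[(2-methylidenebut-3-yn-1-yl)oxy]silane | C#CC(=C)CO[Si](C)(C)C(C)(C)C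
F3 | step 6 | 2-{3-[(tert-butyldimethylsilyl)oxy]prop-1-en-2-yl}-4-methoxy-5-methylphenyl (2E)-2-methylbut-2-enoate | C/C=C(\C)C(=O)Oc1cc(C)c(OC)cc1C(=C)CO[Si](C)(C)C(C)(C)C
F4 | step 6 | 2-(3-hydroxyprop-1-en-2-yl)-4-methoxy-5-methylphenyl (2E)-2-methylbut-2-enoate | C/C=C(\C)C(=O)Oc1cc(C)c(OC)cc1C(=C)CO
F5 | step 6 | 2-[(2S)-2-(hydroxymethyl)oxiran-2-yl]-4-methoxy-5-methylphenyl (2E)-2-methylbut-2-enoate | C/C=C(\C)C(=O)Oc1cc(C)c(OC)cc1[C@]1(CO)CO1
F6 | step 2 | rac-{2-[(trimethylsilyl)ethynyl]oxiran-2-yl}methanol | C[Si](C)(C)C#CC1(CO)CO1
F7 | step 2 | [(2S)-2-[(trimethylsilyl)ethynyl]oxiran-2-yl]methyl acetate | C[Si](C)(C)C#C[C@@]1(COC(C)=O)CO1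
F8 | step 4 | [(2S)-2-ethynyloxiran-2-yl]methanol | C#C[C@]1(CO)CO1
A1 | direct plan | 1,4-dimethoxy-2-methylbenzene | Cc1cc(OC)ccc1OC
A2 | direct plan | 2-chloro-1-(2-hydroxy-5-methoxy-4-methylphenyl)ethan-1-one | O=C(CCl)c1cc(OC)c(C)cc1O
A3 | direct plan | (2R)-2-[5-methoxy-4-methyl-2-(triisopropylsilyloxy)phenyl]oxirane | COc1cc([C@@H]2CO2)c(O[Si](C(C)C)(C(C)C)C(C)C)cc1C
A4 | direct plan | [(2R)-2-[5-methoxy-4-methyl-2-(triisopropylsilyloxy)phenyl]oxiran-2-yl]methyl 3-methylbutanoate | COc1cc([C@]2(COC(=O)CC(C)C)CO2)c(O[Si](C(C)C)(C(C)C)C(C)C)cc1C
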